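**Plan**

- Retrosynthesis: after removal of two aryl allyl ethers, the arylglycerol (ring A, C7''–C9'') is cut at the C8''–O bond to the ring B oxygen and traced to an α-aryloxy β-keto ester. The furofuran is cut at its two benzylic C–O bonds (C7–O, C7'–O) to an open-chain tetraol, and this at C7–C8 and C8'–C7' to a lithiated ring B dithiane, a 5-menthyloxybutenolide (C8, C8', C9, C9') and the ring C aldehyde.
- Forward: the three pieces are joined in one operation in which no ring forms. Dithiane hydrolysis and LiAlH4 give the tetraol, and one double cycloetherification closes both tetrahydrofuran rings together. The ring B phenol is then unmasked, alkylated with the ring A bromo keto ester, reduced enzymatically and with NaBH4, and deallylated.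
- Enabling feature: C8 and C8' are adjacent ring-fusion carbons, each attached to one benzylic carbon (C7 on ring B, C7' on ring C) and one CH2O carbon (C9, C9'). This is the pattern of a 3,4-disubstituted butanolide, so a butenolide can take the C7 acyl anion at its β-carbon and the C7' aldehyde at its α-carbon.
- Stereochemistry: the acetal carbon C9, fixed by crystallisation of the (+)-menthol acetal, directs C8, and C8 directs C8'. C7 and C7' follow from C8/C8' when the benzylic cations close to the exo-aryl, cis-fused bicycle. C7'' and C8'' are set together by an anti-selective ketoreductase under dynamic kinetic resolution.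
- Protecting groups: a TIPS ether on ring B (removed by fluoride mid-route) and allyl ethers on rings A and C (removed last with Pd(PPh3)4), so that neither hydrogen nor acid meets the three benzylic C–O bonds.

Key step: step 6

Remark: lignan numbering is used (ring B, C7–C9: the furofuran half carrying the aryl ether; ring C, C7'–C9': the free-phenol half; ring A, C7''–C9'': the arylglycerol). The target is read as (7R,8S,7'R,8'S,7''R,8''S), an erythro arylglycerol ether of the (1R,3aS,4R,6aS)-furofuran. Carbinol centres formed without control (C7' in 13 and 14, C7 and C7' in 15) converge in step 9 and are drawn as one epimer.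

Abbreviations: Men = (1S,2R,5S)-5-methyl-2-(propan-2-yl)cyclohexyl; TIPS = tri(propan-2-yl)silyl; allyl = prop-2-en-1-yl.

**Route**

Step 1
Reactants: 1 furfural
Product: 2 5-hydroxyfuran-2(5H)-one (racemic hemiacetal)
Conditions: O2, hν (visible), methylene blue (3,7-bis(dimethylamino)phenothiazin-5-ium chloride, cat.), MeOH, rt
Reagents that add atoms: dioxygen, O=O
Why: Sensitised photooxygenation of a furan, in which singlet oxygen adds across C2 and C5 in a [4+2] sense and methanolysis of the adduct expels the formyl carbon as methyl formate, leaving the hydroxybutenolide.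

Step 2
Reactants: 2 5-hydroxyfuran-2(5H)-one; 3 (+)-menthol
Product: 5 (5S)-5-(Men-oxy)furan-2(5H)-one, via C5-epimeric acetal 4 (not isolated)
Conditions: camphor-10-sulfonic acid (cat.), toluene, reflux, Dean–Stark; crystallisation from petroleum ether, mother liquor re-equilibrated with the acid and recrystallised
Reagents that add atoms: none
Why: Acid-catalysed acetalisation gives both C5 epimers, which interconvert under the acid, so that crystallisation of the less soluble (5S)-diastereomer 5 drains epimer 4 (crystallisation-induced diastereomer transformation); the (5S) assignment rests on the mirror-image relationship to the known crystalline (5R)-acetal of (−)-menthol.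

Step 3
Reactants: 6 vanillin; 7 propane-1,3-dithiol
Product: 8 4-(1,3-dithian-2-yl)-2-methoxyphenol
Conditions: BF3·OEt2 (cat.), CH2Cl2, 0 °C to rt
Reagents that add atoms: none
Why: Lewis acid-catalysed dithioacetalisation of an aromatic aldehyde, which tolerates the free phenol.

Step 4
Reactants: 8 4-(1,3-dithian-2-yl)-2-methoxyphenol
Product: 9 [4-(1,3-dithian-2-yl)-2-methoxyphenoxy]tri(propan-2-yl)silane (ring B dithiane)
Conditions: iPr3SiCl, imidazole, DMF, rt
Reagents that add atoms: chlorotri(propan-2-yl)silane, CC(C)[Si](Cl)(C(C)C)C(C)C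
Why: Standard imidazole-mediated silylation of a phenol; the aryl TIPS ether should withstand n-BuLi at low temperature, MeI, LiAlH4 at 0 °C and MsCl/pyridine and later be cleaved by fluoride in the presence of allyl ethers.

Step 5
Reactants: 6 vanillin
Product: 10 3-methoxy-4-(allyloxy)benzaldehyde (ring C aldehyde)
Conditions: allyl bromide, K2CO3, DMF, rt
Reagents that add atoms: allyl bromide, C=CCBr
Why: Williamson etherification of the phenoxide; allyl is chosen because Pd(PPh3)4 removes it at the end without hydrogen or acid.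

Step 6
Reactants: 9 ring B dithiane; 5 (5S)-menthyloxybutenolide; 10 ring C aldehyde
Product: 13 (3R,4S,5S)-3-{hydroxy[3-methoxy-4-(allyloxy)phenyl]methyl}-4-{2-[3-methoxy-4-(TIPS-oxy)phenyl]-1,3-dithian-2-yl}-5-(Men-oxy)oxolan-2-one (C7' carbinol epimers), via 2-lithiodithiane 11 (not isolated), via lithium lactone enolate 12 (not isolated)
Conditions: n-BuLi, THF, −78 to −20 °C; then 5, −78 °C; then 10, −78 °C; AcOH, −78 °C
Reagents that add atoms: none
Why: n-BuLi removes the acidic C2–H of 9, and the sulfur-stabilised benzylic anion 11 (an acyl anion equivalent for C7) adds 1,4 to butenolide 5, forming C7–C8 and lithium enolate 12, which then adds to the carbonyl of 10 to form C8'–C7'. The closest known reaction type is the tandem conjugate addition–aldol trapping of 2-aryl-1,3-dithiane anions on 5-alkoxybutenolides, well established for lignan skeletons; no ring is formed in this step. C8 (lactone C4) is controlled by the C5 acetal centre, the nucleophile entering anti to the menthyloxy group, so that the (5S)-acetal gives (4S). C8' (lactone C3) is controlled by C8, the aldehyde approaching the enolate face opposite the bulky dithianyl group to give the 3,4-trans (3R) centre, while the carbinol C7' forms without control and both epimers are funnelled to one product in step 9. The step needs 1,4- rather than 1,2-addition, secured by the soft, hindered aryl dithianyl anion meeting an unhindered β-carbon, and it needs the aldolate kept from reverting, secured by the acetic acid quench at −78 °C.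

Step 7
Reactants: 13 dithiane aldol adduct
Product: 14 (3R,4S,5S)-3-{hydroxy[3-methoxy-4-(allyloxy)phenyl]methyl}-4-[3-methoxy-4-(TIPS-oxy)benzoyl]-5-(Men-oxy)oxolan-2-one (C7' carbinol epimers)
Conditions: MeI (excess), CaCO3, MeCN/H2O 9:1, 45 °C
Reagents that add atoms: water, O
Why: Alkylative dethioacetalisation, in which S-methylation turns sulfur into a leaving group and the aryl-stabilised thionium ion is hydrolysed under carbonate buffering, chosen over divalent mercury salts or oxidants to spare the allyl alkene, the electron-rich arenes, the acetal and the β-hydroxy lactone.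

Step 8
Reactants: 14 keto lactone
Product: 15 (2S,3S)-2-{hydroxy[3-methoxy-4-(allyloxy)phenyl]methyl}-3-{hydroxy[3-methoxy-4-(TIPS-oxy)phenyl]methyl}butane-1,4-diol (epimer mixture at both carbinol carbons)
Conditions: LiAlH4, THF, 0 °C to rt; H2O, aq NaOH work-up
Reagents that add atoms: none
Why: Hydride reduction of the ketone and of the lactone, after which the ring-opened C9 acetal carbon expels menthoxide and is reduced to CH2OH as well, so that the auxiliary leaves as recoverable (+)-menthol while C8 and C8' are untouched.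

Step 9
Reactants: 15 tetraol
Product: 16 {2-methoxy-4-[(1R,3aS,4R,6aS)-4-(3-methoxy-4-(allyloxy)phenyl)tetrahydro-1H,3H-furo[3,4-c]furan-1-yl]phenoxy}tri(propan-2-yl)silane
Conditions: MsCl, pyridine, 0 °C to rt
Reagents that add atoms: none
Why: Cyclodehydration by sulfonate activation, in which the electron-rich benzylic carbinols ionise after mesylation and each cation is captured by the 1,4-related primary hydroxyl to close a tetrahydrofuran, the cis ring fusion being dictated by C8 and C8' and each aryl group taking the exo position on the convex face, so that C7 and C7' both become R whichever carbinol epimers enter.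

Step 10
Reactants: 16 furofuran silyl ether
Product: 17 2-methoxy-4-[(1R,3aS,4R,6aS)-4-(3-methoxy-4-(allyloxy)phenyl)tetrahydro-1H,3H-furo[3,4-c]furan-1-yl]phenol
Conditions: Bu4NF, AcOH, THF, 0 °C
Reagents that add atoms: none
Why: Fluoride-induced cleavage of the aryl silyl ether, buffered with acetic acid so that the liberated phenoxide stays mild, with the allyl ether and the furofuran inert.

Step 11
Reactants: 18 acetovanillone
Product: 19 1-[3-methoxy-4-(allyloxy)phenyl]ethan-1-one
Conditions: allyl bromide, K2CO3, DMF, rt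
Reagents that add atoms: allyl bromide, C=CCBr
Why: Williamson etherification of the phenoxide of acetovanillone.

Step 12
Reactants: 19 O-allylacetovanillone
Product: 20 ethyl 3-[3-methoxy-4-(allyloxy)phenyl]-3-oxopropanoate
Conditions: NaH, (EtO)2CO, THF, reflux; AcOH quench
Reagents that add atoms: diethyl carbonate, CCOC(=O)OCC
Why: Crossed Claisen condensation of the methyl ketone enolate with diethyl carbonate, driven to completion by deprotonation of the β-keto ester product.

Step 13
Reactants: 20 β-keto ester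
Product: 21 ethyl 2-bromo-3-[3-methoxy-4-(allyloxy)phenyl]-3-oxopropanoate (racemic)
Conditions: NBS, Mg(ClO4)2 (cat.), EtOAc, 0 °C to rt
Reagents that add atoms: N-bromosuccinimide, O=C1CCC(=O)N1Br
Why: Lewis acid-catalysed electrophilic α-bromination of the enolised 1,3-dicarbonyl, which reacts far faster than the unactivated allyl alkene or the acyl-deactivated arene in this non-nucleophilic medium.

Step 14
Reactants: 17 ring B phenol; 21 bromo keto ester
Product: 22 ethyl 2-{2-methoxy-4-[(1R,3aS,4R,6aS)-4-(3-methoxy-4-(allyloxy)phenyl)tetrahydro-1H,3H-furo[3,4-c]furan-1-yl]phenoxy}-3-[3-methoxy-4-(allyloxy)phenyl]-3-oxopropanoate (interconverting C8'' epimers)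
Conditions: K2CO3, acetone, rt
Reagents that add atoms: none
Why: SN2 O-alkylation of the phenoxide by the doubly activated secondary bromide, the classical entry to arylglycerol β-aryl ether precursors, with C8'' arising as an interconverting epimer pair as the next step requires.

Step 15
Reactants: 22 α-aryloxy β-keto ester
Product: 23 ethyl (2R,3R)-3-hydroxy-2-{2-methoxy-4-[(1R,3aS,4R,6aS)-4-(3-methoxy-4-(allyloxy)phenyl)tetrahydro-1H,3H-furo[3,4-c]furan-1-yl]phenoxy}-3-[3-methoxy-4-(allyloxy)phenyl]propanoate
Conditions: anti-selective NADPH-dependent ketoreductase (picked from a commercial panel for (3R), anti delivery), NADP+ (nicotinamide adenine dinucleotide phosphate, cat.), i-PrOH, KH2PO4/K2HPO4 buffer pH 7, DMSO co-solvent, 30 °C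
Reagents that add atoms: none
Why: Ketoreductase-catalysed reduction under dynamic kinetic resolution, a known process for 2-substituted 3-aryl-3-oxopropanoates, in which C8'' epimerises through the enol at neutral pH while an enzyme chosen for (3R) hydride delivery to the (2R)-epimer gives the anti (erythro) product, so that C7'' is set by the enzyme and C8'' by its preference between the equilibrating epimers.

Step 16
Reactants: 23 anti hydroxy ester
Product: 24 (1R,2S)-2-{2-methoxy-4-[(1R,3aS,4R,6aS)-4-(3-methoxy-4-(allyloxy)phenyl)tetrahydro-1H,3H-furo[3,4-c]furan-1-yl]phenoxy}-1-[3-methoxy-4-(allyloxy)phenyl]propane-1,3-diol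
Conditions: NaBH4, EtOH/THF, 0 °C to rt
Reagents that add atoms: none
Why: Borohydride reduction of the ester, activated by its α-aryloxy and β-hydroxy groups, to the primary alcohol in a protic medium that leaves the allyl alkenes alone and is too mild for retro-aldol cleavage or epimerisation at C8''.

Step 17
Reactants: 24 bis-allyl ether
Product: 25 (1R,2S)-1-(4-hydroxy-3-methoxyphenyl)-2-{4-[(1R,3aS,4R,6aS)-4-(4-hydroxy-3-methoxyphenyl)tetrahydro-1H,3H-furo[3,4-c]furan-1-yl]-2-methoxyphenoxy}propane-1,3-diol (target)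
Conditions: Pd(PPh3)4 (5 mol%), morpholine, THF, rt
Reagents that add atoms: none
Why: Tsuji–Trost-type deallylation, in which zerovalent palladium ionises both aryl allyl ethers and morpholine captures the allyl groups under neutral, non-reductive conditions that spare the two furofuran benzylic ethers and the benzylic alcohol.

**Compound list**

1 | furfural | O=Cc1ccco1 | starting material
2 | 5-hydroxyfuran-2(5H)-one (racemic) | O=C1C=CC(O)O1 | intermediate
3 | (+)-menthol, (1S,2R,5S) | CC(C)[C@H]1CC[C@H](C)C[C@@H]1O | starting material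
4 | (5R)-5-(Men-oxy)furan-2(5H)-one (C5 epimer of 5) | O=C1C=C[C@H](O[C@H]2C[C@@H](C)CC[C@@H]2C(C)C)O1 | intermediate (not isolated)
5 | (5S)-5-(Men-oxy)furan-2(5H)-one | O=C1C=C[C@@H](O[C@H]2C[C@@H](C)CC[C@@H]2C(C)C)O1 | intermediate
6 | vanillin | COc1cc(C=O)ccc1O | starting material
7 | propane-1,3-dithiol | SCCCS | starting material
8 | 4-(1,3-dithian-2-yl)-2-methoxyphenol | COc1cc(ccc1O)C1SCCCS1 | intermediate
9 | [4-(1,3-dithian-2-yl)-2-methoxyphenoxy]tri(propan-2-yl)silane | COc1cc(ccc1O[Si](C(C)C)(C(C)C)C(C)C)C1SCCCS1 | intermediate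
10 | 3-methoxy-4-(allyloxy)benzaldehyde | COc1cc(C=O)ccc1OCC=C | intermediate
11 | 2-lithio-2-[3-methoxy-4-(TIPS-oxy)phenyl]-1,3-dithiane | [Li]C1(SCCCS1)c1ccc(O[Si](C(C)C)(C(C)C)C(C)C)c(OC)c1 | intermediate (not isolated)
12 | lithium (4S,5S)-4-{2-[3-methoxy-4-(TIPS-oxy)phenyl]-1,3-dithian-2-yl}-5-(Men-oxy)-4,5-dihydrofuran-2-olate | [Li]OC1=C[C@H](C2(SCCCS2)c2ccc(O[Si](C(C)C)(C(C)C)C(C)C)c(OC)c2)[C@@H](O[C@H]2C[C@@H](C)CC[C@@H]2C(C)C)O1 | intermediate (not isolated)
13 | (3R,4S,5S)-3-{hydroxy[3-methoxy-4-(allyloxy)phenyl]methyl}-4-{2-[3-methoxy-4-(TIPS-oxy)phenyl]-1,3-dithian-2-yl}-5-(Men-oxy)oxolan-2-one (C7' epimers; R carbinol drawn) | O=C1[C@@H]([C@@H](O)c2ccc(OCC=C)c(OC)c2)[C@H](C2(SCCCS2)c2ccc(O[Si](C(C)C)(C(C)C)C(C)C)c(OC)c2)[C@@H](O[C@H]2C[C@@H](C)CC[C@@H]2C(C)C)O1 | intermediate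
14 | (3R,4S,5S)-3-{hydroxy[3-methoxy-4-(allyloxy)phenyl]methyl}-4-[3-methoxy-4-(TIPS-oxy)benzoyl]-5-(Men-oxy)oxolan-2-one (C7' epimers; R carbinol drawn) | O=C1[C@@H]([C@@H](O)c2ccc(OCC=C)c(OC)c2)[C@H](C(=O)c2ccc(O[Si](C(C)C)(C(C)C)C(C)C)c(OC)c2)[C@@H](O[C@H]2C[C@@H](C)CC[C@@H]2C(C)C)O1 | intermediate
15 | (2S,3S)-2-{hydroxy[3-methoxy-4-(allyloxy)phenyl]methyl}-3-{hydroxy[3-methoxy-4-(TIPS-oxy)phenyl]methyl}butane-1,4-diol (carbinol epimer mixture; R,R carbinols drawn) | OC[C@@H]([C@@H](O)c1ccc(OCC=C)c(OC)c1)[C@H]([C@@H](O)c1ccc(O[Si](C(C)C)(C(C)C)C(C)C)c(OC)c1)CO | intermediate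
16 | {2-methoxy-4-[(1R,3aS,4R,6aS)-4-(3-methoxy-4-(allyloxy)phenyl)tetrahydro-1H,3H-furo[3,4-c]furan-1-yl]phenoxy}tri(propan-2-yl)silane | COc1cc(ccc1O[Si](C(C)C)(C(C)C)C(C)C)[C@@H]1OC[C@@H]2[C@H]1CO[C@H]2c1ccc(OCC=C)c(OC)c1 | intermediate
17 | 2-methoxy-4-[(1R,3aS,4R,6aS)-4-(3-methoxy-4-(allyloxy)phenyl)tetrahydro-1H,3H-furo[3,4-c]furan-1-yl]phenol | COc1cc(ccc1O)[C@@H]1OC[C@@H]2[C@H]1CO[C@H]2c1ccc(OCC=C)c(OC)c1 | intermediate
18 | acetovanillone, 1-(4-hydroxy-3-methoxyphenyl)ethan-1-one | CC(=O)c1ccc(O)c(OC)c1 | starting material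
19 | 1-[3-methoxy-4-(allyloxy)phenyl]ethan-1-one | CC(=O)c1ccc(OCC=C)c(OC)c1 | intermediate
20 | ethyl 3-[3-methoxy-4-(allyloxy)phenyl]-3-oxopropanoate | CCOC(=O)CC(=O)c1ccc(OCC=C)c(OC)c1 | intermediate
21 | ethyl 2-bromo-3-[3-methoxy-4-(allyloxy)phenyl]-3-oxopropanoate (racemic) | CCOC(=O)C(Br)C(=O)c1ccc(OCC=C)c(OC)c1 | intermediate
22 | ethyl 2-{2-methoxy-4-[(1R,3aS,4R,6aS)-4-(3-methoxy-4-(allyloxy)phenyl)tetrahydro-1H,3H-furo[3,4-c]furan-1-yl]phenoxy}-3-[3-methoxy-4-(allyloxy)phenyl]-3-oxopropanoate (labile C8'' left undefined) | CCOC(=O)C(Oc1ccc(cc1OC)[C@@H]1OC[C@@H]2[C@H]1CO[C@H]2c1ccc(OCC=C)c(OC)c1)C(=O)c1ccc(OCC=C)c(OC)c1 | intermediate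
23 | ethyl (2R,3R)-3-hydroxy-2-{2-methoxy-4-[(1R,3aS,4R,6aS)-4-(3-methoxy-4-(allyloxy)phenyl)tetrahydro-1H,3H-furo[3,4-c]furan-1-yl]phenoxy}-3-[3-methoxy-4-(allyloxy)phenyl]propanoate | C=CCOc1ccc(cc1OC)[C@@H](O)[C@H](C(=O)OCC)Oc1ccc(cc1OC)[C@@H]1OC[C@@H]2[C@H]1CO[C@H]2c1ccc(OCC=C)c(OC)c1 | intermediate
24 | (1R,2S)-2-{2-methoxy-4-[(1R,3aS,4R,6aS)-4-(3-methoxy-4-(allyloxy)phenyl)tetrahydro-1H,3H-furo[3,4-c]furan-1-yl]phenoxy}-1-[3-methoxy-4-(allyloxy)phenyl]propane-1,3-diol | C=CCOc1ccc(cc1OC)[C@@H](O)[C@H](CO)Oc1ccc(cc1OC)[C@@H]1OC[C@@H]2[C@H]1CO[C@H]2c1ccc(OCC=C)c(OC)c1 | intermediate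
25 | (1R,2S)-1-(4-hydroxy-3-methoxyphenyl)-2-{4-[(1R,3aS,4R,6aS)-4-(4-hydroxy-3-methoxyphenyl)tetrahydro-1H,3H-furo[3,4-c]furan-1-yl]-2-methoxyphenoxy}propane-1,3-diol | COc1cc([C@@H](O)[C@H](CO)Oc2ccc([C@@H]3OC[C@@H]4[C@H]3CO[C@H]4c3ccc(O)c(OC)c3)cc2OC)ccc1O | target

**Summary and risks**

Total steps: 17. Longest linear sequence: 11 steps (1, 2, 6, 7, 8, 9, 10, 14, 15, 16, 17).

Steps most likely to fail:

1. Step 15. The large, poorly water-soluble keto ester 22 may not be accepted by any enzyme of the panel, hydride may be delivered with syn instead of anti selectivity, or epimerisation at C8'' may be slower than reduction so that the resolution is not dynamic. The fallback sets out from 22 and comes back at 23. Transfer hydrogenation under dynamic kinetic resolution with RuCl[(R,R)-TsDPEN](p-cymene) in HCO2H/Et3N is expected to follow the syn preference known for α-oxygenated β-keto esters and should give the syn (2R,3S)-hydroxy ester F1. Mitsunobu inversion of its benzylic carbinol (4-nitrobenzoic acid, PPh3, DIAD, THF, 0 °C) should give the (2R,3R)-4-nitrobenzoate F2. Ethanolysis (K2CO3, EtOH, 0 °C) then removes the activated aryl ester without exchanging the ethyl ester and returns 23.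

2. Step 6. Aldol capture of the hindered enolate may be incomplete or may revert (retro-aldol on warming, proton transfer), or 1,2-addition may compete. The fallback sets out from 9, 5 and 10 and comes back at 13. Enolate 12 is generated as in step 6 and trapped irreversibly by C-acylation instead. For this, 10 is oxidised (NaClO2, NaH2PO4, 2-methylbut-2-ene, t-BuOH/H2O) to 3-methoxy-4-(allyloxy)benzoic acid F3, which (COCl)2 with catalytic DMF converts into 3-methoxy-4-(allyloxy)benzoyl chloride F4. Addition of F4 to 12 at −78 °C, with one further equivalent of LiN(SiMe3)2 to absorb the acidic proton of the product, should give the trans β-keto lactone F5. NaBH4 (MeOH/THF, −40 °C) should reduce only its aryl ketone and return 13 as the carbinol epimer mixture.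

3. Step 14. The phenoxide may attack bromine instead of carbon (halogen transfer, which returns 20 and brominates the phenol), or the bromide may decompose under base before substitution. The fallback sets out from 20 and 17 and comes back at 22. Diazo transfer (4-acetamidobenzenesulfonyl azide, Et3N, MeCN) converts 20 into ethyl 2-diazo-3-[3-methoxy-4-(allyloxy)phenyl]-3-oxopropanoate F6. Rh2(OAc)4-catalysed O–H insertion of the derived carbenoid into phenol 17 (CH2Cl2, rt, slow addition of F6) forms the same C8''–O bond under neutral conditions and gives 22.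

Further compounds
F1 | step 15 | ethyl (2R,3S)-3-hydroxy-2-{2-methoxy-4-[(1R,3aS,4R,6aS)-4-(3-methoxy-4-(allyloxy)phenyl)tetrahydro-1H,3H-furo[3,4-c]furan-1-yl]phenoxy}-3-[3-methoxy-4-(allyloxy)phenyl]propanoate (syn hydroxy ester) | C=CCOc1ccc(cc1OC)[C@H](O)[C@H](C(=O)OCC)Oc1ccc(cc1OC)[C@@H]1OC[C@@H]2[C@H]1CO[C@H]2c1ccc(OCC=C)c(OC)c1
F2 | step 15 | ethyl (2R,3R)-2-{2-methoxy-4-[(1R,3aS,4R,6aS)-4-(3-methoxy-4-(allyloxy)phenyl)tetrahydro-1H,3H-furo[3,4-c]furan-1-yl]phenoxy}-3-[3-methoxy-4-(allyloxy)phenyl]-3-[(4-nitrobenzoyl)oxy]propanoate | C=CCOc1ccc(cc1OC)[C@@H](OC(=O)c1ccc(cc1)[N+](=O)[O-])[C@H](C(=O)OCC)Oc1ccc(cc1OC)[C@@H]1OC[C@@H]2[C@H]1CO[C@H]2c1ccc(OCC=C)c(OC)c1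
F3 | step 6 | 3-methoxy-4-(allyloxy)benzoic acid | OC(=O)c1ccc(OCC=C)c(OC)c1
F4 | step 6 | 3-methoxy-4-(allyloxy)benzoyl chloride | ClC(=O)c1ccc(OCC=C)c(OC)c1
F5 | step 6 | (3R,4S,5S)-3-[3-methoxy-4-(allyloxy)benzoyl]-4-{2-[3-methoxy-4-(TIPS-oxy)phenyl]-1,3-dithian-2-yl}-5-(Men-oxy)oxolan-2-one | O=C1[C@@H](C(=O)c2ccc(OCC=C)c(OC)c2)[C@H](C2(SCCCS2)c2ccc(O[Si](C(C)C)(C(C)C)C(C)C)c(OC)c2)[C@@H](O[C@H]2C[C@@H](C)CC[C@@H]2C(C)C)O1
F6 | step 14 | ethyl 2-diazo-3-[3-methoxy-4-(allyloxy)phenyl]-3-oxopropanoate | CCOC(=O)C(=[N+]=[N-])C(=O)c1ccc(OCC=C)c(OC)c1
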